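**Retrosynthetic overview**

1. Feature: the cyclopentenone shares one bond with the five-membered indane ring; one end is the tertiary carbinol carbon (O, aryl), the other the CH that carries the ketone C=O and the spiro ketal carbon. Oxygen on one carbon and carbonyl on its neighbour is the pattern left by a ketene adding across an enol ether.
2. Cyclopentenone ⇒ cyclopentanone (desaturation) ⇒ cyclobutanone (one-carbon ring expansion) ⇒ dichloroketene + enol ether of a spiroketal indanone with a chiral 1-arylethanol ([2+2], both stereocentres).
3. Enol ether ⇒ enol triflate ⇒ indanone (Parham cyclisation of an aryl iodide onto an ester) ⇒ ketal carbon from a naphthodioxinylium ion and a ketene silyl acetal ⇒ aryl aldehyde acetal of 1,8-dihydroxynaphthalene.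
4. The phenalenone ring is built first, as a 2,3-dihydrophenalen-1-one by Friedel–Crafts annulation of 6-methoxy-2-naphthyl tosylate, because acylation after the electron-rich dioxynaphthalene is in place would not be selective. It is carried as a dioxolane and dehydrogenated together with the cyclopentanone.
5. Ring order: dihydrophenalenone ring, naphthodioxine, indanone five-ring, cyclobutanone, cyclopentanone, then both enones.

Key step: step 14

Assumption: the enol ether reacts through the s-trans conformer usual for this auxiliary; whichever enantiomer of the alcohol delivers the drawn cycloadduct is taken.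

**Route**

Step 1
Reactants: 1 6-methoxy-2-naphthol
Product: 2 6-methoxynaphthalen-2-yl 4-methylbenzenesulfonate
Conditions: TsCl, Et3N, DMAP (cat.), CH2Cl2, 0 °C to rt
Reagents that add atoms: 4-toluenesulfonyl chloride, Cc1ccc(cc1)S(=O)(=O)Cl
Why: O-Sulfonylation of the naphthol gives an acid-stable and only weakly donating sulfonate, so that in the Friedel–Crafts steps the methoxy-bearing ring alone directs the electrophile.

Step 2
Reactants: 2 6-methoxynaphthalen-2-yl 4-methylbenzenesulfonate; 3 3-chloropropanoyl chloride
Product: 4 5-(3-chloropropanoyl)-6-methoxynaphthalen-2-yl 4-methylbenzenesulfonate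
Conditions: AlCl3, CH2Cl2, 0 °C
Reagents that add atoms: none
Why: Friedel–Crafts acylation should occur at C5, the alpha carbon ortho to the methoxy group and the most nucleophilic site of a 2-methoxynaphthalene, while the sulfonate-bearing ring is less activated and the low temperature spares the ortho methoxy group from AlCl3.

Step 3
Reactants: 4 5-(3-chloropropanoyl)-6-methoxynaphthalen-2-yl 4-methylbenzenesulfonate
Product: 5 9-methoxy-1-oxo-2,3-dihydro-1H-phenalen-5-yl 4-methylbenzenesulfonate
Conditions: CF3SO3H, ClCH2CH2Cl, 60 °C
Reagents that add atoms: none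
Why: In the strong acid HCl is lost to give the aryl vinyl ketone, and its protonated form alkylates the peri carbon C4, activated across the ring by the methoxy group, in an intramolecular Friedel–Crafts cycloalkylation that can only close the six-membered ring because the ortho carbon carries OMe.

Step 4
Reactants: 5 9-methoxy-1-oxo-2,3-dihydro-1H-phenalen-5-yl 4-methylbenzenesulfonate
Product: 6 5-hydroxy-9-methoxy-2,3-dihydro-1H-phenalen-1-one
Conditions: KOH, MeOH–THF–H2O, 60 °C, degassed; then aq. NH4Cl
Reagents that add atoms: none
Why: Hydroxide attacks sulfur of the aryl sulfonate (saponification with S–O cleavage) and frees the naphthol that must direct the next substitution, oxygen being excluded because the ketone enolate is easily oxidised.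

Step 5
Reactants: 6 5-hydroxy-9-methoxy-2,3-dihydro-1H-phenalen-1-one
Product: 7 5-hydroxy-9-methoxy-1-oxo-2,3-dihydro-1H-phenalene-6-carbaldehyde
Conditions: Cl2CHOMe, TiCl4, CH2Cl2, 0 °C; then aq. HCl
Reagents that add atoms: dichloromethyl methyl ether, COC(Cl)Cl; water, O
Why: Rieche formylation of the titanium naphtholate should go to C6, the alpha carbon ortho to oxygen that 2-naphthols always use, the other ortho carbon C4 being a beta position.

Step 6
Reactants: 7 5-hydroxy-9-methoxy-1-oxo-2,3-dihydro-1H-phenalene-6-carbaldehyde
Product: 8 6-formyl-9-methoxy-1-oxo-2,3-dihydro-1H-phenalen-5-yl trifluoromethanesulfonate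
Conditions: Tf2O, pyridine, CH2Cl2, 0 °C
Reagents that add atoms: trifluoromethanesulfonic anhydride, O=S(=O)(OS(=O)(=O)C(F)(F)F)C(F)(F)F
Why: O-Triflation of the hydrogen-bonded ortho-hydroxy aldehyde turns the directing oxygen into a leaving group for palladium chemistry.

Step 7
Reactants: 8 6-formyl-9-methoxy-1-oxo-2,3-dihydro-1H-phenalen-5-yl trifluoromethanesulfonate
Product: 10 5-iodo-9-methoxy-1-oxo-2,3-dihydro-1H-phenalene-6-carbaldehyde, via aryl trimethylstannane 9 (not isolated)
Conditions: (Me3Sn)2, Pd(PPh3)4 (cat.), LiCl, 1,4-dioxane, 100 °C; then I2, CH2Cl2, 0 °C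
Reagents that add atoms: iodine, [I][I]
Why: Palladium-catalysed stannylation of the aryl triflate with hexamethylditin (Stille-type coupling, LiCl assisting transmetallation) followed by ipso-iododestannylation puts iodine on the beta carbon ortho to the aldehyde, a pattern that electrophilic halogenation could not give and that is needed for halogen–lithium exchange.

Step 8
Reactants: 10 5-iodo-9-methoxy-1-oxo-2,3-dihydro-1H-phenalene-6-carbaldehyde; 11 1,8-dihydroxynaphthalene
Product: 12 5-iodo-9-methoxy-6-(naphtho[1,8-de][1,3]dioxin-2-yl)-2,3-dihydro-1H-phenalen-1-one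
Conditions: TsOH·H2O (cat.), toluene, reflux, Dean–Stark
Reagents that add atoms: none
Why: Acid-catalysed acetalisation with azeotropic removal of water is selective for the aldehyde, because the peri diol closes the six-membered dioxine ring readily whereas the hindered, conjugated aryl ketone does not ketalise with a phenolic diol under these conditions.

Step 9
Reactants: 12 5-iodo-9-methoxy-6-(naphtho[1,8-de][1,3]dioxin-2-yl)-2,3-dihydro-1H-phenalen-1-one; 13 1-(tert-butyldimethylsilyloxy)-1-methoxyethene
Product: 15 methyl 2-[2-(5-iodo-9-methoxy-1-oxo-2,3-dihydro-1H-phenalen-6-yl)naphtho[1,8-de][1,3]dioxin-2-yl]acetate, via dioxinylium tetrafluoroborate 14 (not isolated)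
Conditions: Ph3CBF4, CH2Cl2, rt; then 13, −78 °C; Et3N quench
Reagents that add atoms: none
Why: Hydride abstraction by the trityl cation from the acetal C–H, which is benzylic and flanked by two oxygens, should give the dioxinylium ion, and this dioxycarbenium ion is attacked at carbon by the ketene silyl acetal (Mukaiyama-type addition, as known for dialkoxycarbenium ions made from ortho esters) to create the quaternary ketal carbon with its CH2CO2Me arm, the cold amine quench keeping the BF3 set free from promoting aldol addition to the ring ketone.

Step 10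
Reactants: 15 methyl 2-[2-(5-iodo-9-methoxy-1-oxo-2,3-dihydro-1H-phenalen-6-yl)naphtho[1,8-de][1,3]dioxin-2-yl]acetate
Product: 16 1,3-dioxolane ketal of 15 at the phenalenone C1 carbonyl
Conditions: Me3SiOCH2CH2OSiMe3, Me3SiOTf (cat.), CH2Cl2, −78 to −20 °C; pyridine quench
Reagents that add atoms: 1,2-bis(trimethylsilyloxy)ethane, C[Si](C)(C)OCCO[Si](C)(C)C
Why: Noyori ketalisation, in which the bis-silyl ether of the glycol is transferred under catalytic Me3SiOTf and hexamethyldisiloxane is the irreversible by-product, should mask even this peri-hindered aryl ketone at low temperature without exchanging the robust aryl ketal, so that the organolithium and enolate steps meet a single carbonyl group.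

Step 11
Reactants: 16 1,3-dioxolane ketal of 15
Product: 17 spiroketal indanone (cyclopentanone fused across C5–C6 of the dioxolane-masked 9-methoxy-2,3-dihydrophenalene: C=O on C5; CH2; spiro carbon of the naphtho[1,8-de][1,3]dioxine on C6)
Conditions: tBuLi (2.1 equiv), THF, −100 °C; then AcOH, −100 °C
Reagents that add atoms: none
Why: Parham cyclisation: iodine–lithium exchange at −100 °C is faster than addition of tBuLi to the ester, the aryllithium then attacks the ester carbonyl three atoms away (5-exo-trig) to give the indanone, and the acidic quench at low temperature avoids base-induced loss of an aryloxide from the beta-ketal ketone.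

Step 12
Reactants: 17 spiroketal indanone
Product: 18 enol triflate of 17 (C=C between the former carbonyl carbon on C5 and the former CH2)
Conditions: PhNTf2, THF, −78 °C; KN(SiMe3)2 added last
Reagents that add atoms: N-phenylbis(trifluoromethanesulfonimide), O=S(=O)(N(c1ccccc1)S(=O)(=O)C(F)(F)F)C(F)(F)F
Why: Kinetic deprotonation at the only alpha CH2 and immediate O-sulfonylation of the potassium enolate by the triflimide already present give the alkenyl triflate, the in-flask trapping being chosen so that triflation outruns retro-oxa-Michael opening of the ketal.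

Step 13
Reactants: 18 enol triflate; 19 1-(2,4,6-triisopropylphenyl)ethanol (the enantiomer that leads to the configuration of the target)
Product: 20 chiral enol ether (triflate of 18 replaced by the 1-(2,4,6-triisopropylphenyl)ethoxy group)
Conditions: Pd2(dba)3 (cat.), 2-(di-tert-butylphosphino)-1,1'-binaphthyl (cat.), Cs2CO3, toluene, 80 °C
Reagents that add atoms: none
Why: Palladium-catalysed C–O cross-coupling of an alkenyl triflate with an alcohol: zerovalent palladium inserts into the C–OTf bond, the caesium alkoxide displaces triflate on the metal and the bulky electron-rich phosphine drives C–O reductive elimination, the carbinol stereocentre of the alcohol not being touched.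

Step 14
Reactants: 20 chiral enol ether; 21 trichloroacetyl chloride
Product: 23 cis-fused 2,2-dichlorocyclobutanone (ring-fusion CH S; alkoxy carbon R), via dichloroketene 22 (not isolated)
Conditions: Zn–Cu couple, Et2O, rt, slow addition of 21
Reagents that add atoms: none
Why: Dichloroketene, made by zinc reduction of trichloroacetyl chloride, adds across the enol ether C=C in a concerted but asynchronous [2+2] cycloaddition in which the nucleophilic beta carbon (the vinylic CH next to the spiro ketal) bonds to the ketene carbonyl carbon and the oxygen-bearing carbon bonds to CCl2, as enol ether polarisation dictates. The closest known reaction type is the cycloaddition of dichloroketene to enol ethers of this hindered chiral benzylic alcohol, followed by dechlorination and ring expansion to cyclopentanones. The four-membered ring is closed in the cycloaddition itself, suprafacially on the alkene, so the cyclobutanone is necessarily cis-fused to the indane ring and both stereocentres arise together. Their absolute configuration is set by the auxiliary: in the s-trans conformer with the carbinol C–H in the enol ether plane the triisopropylphenyl ring covers one face, and with the alcohol of the appropriate hand the ketene should add to the other face, giving (S) at the ring-fusion CH and (R) at the alkoxy carbon. The step needs facial selectivity and chemoselectivity for the enol ether over the aromatic rings; the first rests on the auxiliary, the second on the far higher nucleophilicity of the enol ether, and ether as solvent keeps ZnCl2 from opening the dioxolane or the adduct.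

Step 15
Reactants: 23 cis-fused 2,2-dichlorocyclobutanone
Product: 24 cis-fused cyclobutanone (both chlorines replaced by hydrogen; stereocentres unchanged)
Conditions: Zn–Cu couple, NH4Cl, MeOH, rt
Reagents that add atoms: none
Why: Reductive dechlorination of the alpha,alpha-dichloroketone by zinc via zinc enolates protonated by NH4Cl removes both halogens under nearly neutral conditions, which keeps the dioxolane, the benzylic ether and the two ring-fusion stereocentres intact.

Step 16
Reactants: 24 cis-fused cyclobutanone
Product: 25 cyclobutanone with the dihydrophenalen-1-one carbonyl set free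
Conditions: PPTS (cat.), acetone–H2O, 45 °C
Reagents that add atoms: water, O
Why: Acid-catalysed transketalisation to acetone with mild PPTS should hydrolyse the dioxolane of the electron-rich aryl ketone only, since the aryl spiroketal and the auxiliary ether need strong acid and the cyclobutanone is stable to weak acid.

Step 17
Reactants: 25 cyclobutanone diketone
Product: 26 cis-fused cyclopentanone (ring CH–C(=O)–CH2–CH2–C(OR))
Conditions: CH2N2, Et2O–MeOH, 0 °C
Reagents that add atoms: diazomethane, C=[N+]=[N-]
Why: Diazomethane ring expansion of a cyclobutanone (addition to the strained carbonyl, then 1,2-shift with loss of N2): the unsubstituted CH2 should migrate in preference to the tertiary ring-fusion CH, which is hindered and deactivated by the adjacent ketal carbon, so the new methylene lies between C=O and CH2, while the conjugated, unstrained aryl ketone does not react.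

Step 18
Reactants: 26 cis-fused cyclopentanone
Product: 28 bis-enone (cyclopentenone plus 9-methoxyphenalen-1-one; auxiliary ether retained), via bis(trimethylsilyl enol ether) 27 (not isolated)
Conditions: LiN(iPr)2, Me3SiCl, THF, −78 °C; then Pd(OAc)2, MeCN, rt
Reagents that add atoms: none
Why: Double Saegusa–Ito oxidation: the amide base removes a proton from each of the two accessible alpha CH2 groups (the ring-fusion CH is tertiary and flanked by two quaternary carbons) and Pd(OAc)2 turns both silyl enol ethers into enones by palladation and beta-hydride elimination, so the cyclopentenone and the phenalenone are formed in one operation and the base-sensitive saturated beta-ketal ketone is consumed at once.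

Step 19
Reactants: 28 bis-enone
Product: 29 9-hydroxyphenalen-1-one still carrying the auxiliary ether
Conditions: MgI2, toluene–Et2O, rt
Reagents that add atoms: none
Why: Chelation-assisted demethylation: magnesium bound between the phenalenone carbonyl and the peri methoxy oxygen activates this vinylogous ester methyl for SN2 attack by iodide, while the unchelated ketal and auxiliary ether are left alone.

Step 20
Reactants: 29 auxiliary ether of the target
Product: 30 spiropreussione B
Conditions: CF3CO2H, CH2Cl2, 0 °C
Reagents that add atoms: none
Why: Acidolysis of the benzylic ether (SN1-type) should cleave the C–O bond on the auxiliary side, because the 1-(2,4,6-triisopropylphenyl)ethyl cation is well stabilised and loses a proton to the styrene whereas ionisation at the ring carbon would give an antiaromatic oxocyclopentadienyl-type cation, so the tertiary alcohol is released with its configuration and that of the adjacent CH unchanged.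

**Compound list**

1 | 6-methoxy-2-naphthol | COc1ccc2cc(O)ccc2c1 | starting material
2 | 6-methoxynaphthalen-2-yl 4-methylbenzenesulfonate | COc1ccc2cc(OS(=O)(=O)c3ccc(C)cc3)ccc2c1 | intermediate
3 | 3-chloropropanoyl chloride | ClCCC(Cl)=O | starting material
4 | 5-(3-chloropropanoyl)-6-methoxynaphthalen-2-yl 4-methylbenzenesulfonate | COc1ccc2cc(OS(=O)(=O)c3ccc(C)cc3)ccc2c1C(=O)CCCl | intermediate
5 | 9-methoxy-1-oxo-2,3-dihydro-1H-phenalen-5-yl 4-methylbenzenesulfonate | O=C1CCc2cc(OS(=O)(=O)c4ccc(C)cc4)cc3ccc(OC)c1c23 | intermediate
6 | 5-hydroxy-9-methoxy-2,3-dihydro-1H-phenalen-1-one | O=C1CCc2cc(O)cc3ccc(OC)c1c23 | intermediate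
7 | 5-hydroxy-9-methoxy-1-oxo-2,3-dihydro-1H-phenalene-6-carbaldehyde | O=C1CCc2cc(O)c(C=O)c3ccc(OC)c1c23 | intermediate
8 | 6-formyl-9-methoxy-1-oxo-2,3-dihydro-1H-phenalen-5-yl trifluoromethanesulfonate | O=C1CCc2cc(OS(=O)(=O)C(F)(F)F)c(C=O)c3ccc(OC)c1c23 | intermediate
9 | 9-methoxy-1-oxo-5-(trimethylstannyl)-2,3-dihydro-1H-phenalene-6-carbaldehyde (not isolated) | O=C1CCc2cc([Sn](C)(C)C)c(C=O)c3ccc(OC)c1c23 | intermediate
10 | 5-iodo-9-methoxy-1-oxo-2,3-dihydro-1H-phenalene-6-carbaldehyde | O=C1CCc2cc(I)c(C=O)c3ccc(OC)c1c23 | intermediate
11 | 1,8-dihydroxynaphthalene | Oc1cccc2cccc(O)c12 | starting material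
12 | 5-iodo-9-methoxy-6-(naphtho[1,8-de][1,3]dioxin-2-yl)-2,3-dihydro-1H-phenalen-1-one | O=C1CCc2cc(I)c(C4Oc5cccc6cccc(O4)c56)c3ccc(OC)c1c23 | intermediate
13 | 1-(tert-butyldimethylsilyloxy)-1-methoxyethene | C=C(OC)O[Si](C)(C)C(C)(C)C | starting material
14 | 2-(5-iodo-9-methoxy-1-oxo-2,3-dihydro-1H-phenalen-6-yl)naphtho[1,8-de][1,3]dioxin-2-ylium tetrafluoroborate (not isolated) | O=C1CCc2cc(I)c([C+]4Oc5cccc6cccc(O4)c56)c3ccc(OC)c1c23.F[B-](F)(F)F | intermediate
15 | methyl 2-[2-(5-iodo-9-methoxy-1-oxo-2,3-dihydro-1H-phenalen-6-yl)naphtho[1,8-de][1,3]dioxin-2-yl]acetate | O=C1CCc2cc(I)c(C4(CC(=O)OC)Oc5cccc6cccc(O4)c56)c3ccc(OC)c1c23 | intermediate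
16 | 1,3-dioxolane ketal of 15 at the phenalenone C1 carbonyl | C17(OCCO7)CCc2cc(I)c(C4(CC(=O)OC)Oc5cccc6cccc(O4)c56)c3ccc(OC)c1c23 | intermediate
17 | spiroketal indanone: cyclopentanone fused across C5–C6 of the dioxolane-masked 9-methoxy-2,3-dihydrophenalene, C=O on C5, CH2, spiro carbon of the naphtho[1,8-de][1,3]dioxine on C6 | C17(OCCO7)CCc2cc8c(C4(CC8=O)Oc5cccc6cccc(O4)c56)c3ccc(OC)c1c23 | intermediate
18 | enol triflate of 17 | C17(OCCO7)CCc2cc8c(C4(C=C8OS(=O)(=O)C(F)(F)F)Oc5cccc6cccc(O4)c56)c3ccc(OC)c1c23 | intermediate
19 | 1-(2,4,6-triisopropylphenyl)ethanol (one enantiomer; its hand not drawn here or in its ethers) | CC(O)c1c(C(C)C)cc(C(C)C)cc1C(C)C | starting material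
20 | 1-(2,4,6-triisopropylphenyl)ethyl enol ether of 17 | C17(OCCO7)CCc2cc8c(C4(C=C8OC(C)c9c(C(C)C)cc(C(C)C)cc9C(C)C)Oc5cccc6cccc(O4)c56)c3ccc(OC)c1c23 | intermediate
21 | trichloroacetyl chloride | ClC(Cl)(Cl)C(Cl)=O | starting material
22 | dichloroketene (not isolated) | O=C=C(Cl)Cl | intermediate
23 | cis-fused 2,2-dichlorocyclobutanone, (S) at the ring-fusion CH, (R) at the alkoxy carbon | C17(OCCO7)CCc2cc8c(C4([C@@H]%10C(=O)C(Cl)(Cl)[C@]8%10OC(C)c9c(C(C)C)cc(C(C)C)cc9C(C)C)Oc5cccc6cccc(O4)c56)c3ccc(OC)c1c23 | intermediate
24 | cis-fused cyclobutanone, same configuration | C17(OCCO7)CCc2cc8c(C4([C@@H]%10C(=O)C[C@]8%10OC(C)c9c(C(C)C)cc(C(C)C)cc9C(C)C)Oc5cccc6cccc(O4)c56)c3ccc(OC)c1c23 | intermediate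
25 | cyclobutanone with free dihydrophenalen-1-one carbonyl | O=C1CCc2cc8c(C4([C@@H]%10C(=O)C[C@]8%10OC(C)c9c(C(C)C)cc(C(C)C)cc9C(C)C)Oc5cccc6cccc(O4)c56)c3ccc(OC)c1c23 | intermediate
26 | cis-fused cyclopentanone, (S) at the ring-fusion CH, (R) at the alkoxy carbon | O=C1CCc2cc8c(C4([C@@H]%10C(=O)CC[C@]8%10OC(C)c9c(C(C)C)cc(C(C)C)cc9C(C)C)Oc5cccc6cccc(O4)c56)c3ccc(OC)c1c23 | intermediate
27 | bis(trimethylsilyl enol ether) of 26 (not isolated) | C[Si](C)(C)OC1=CCc2cc8c(C4([C@@H]%10C(O[Si](C)(C)C)=CC[C@]8%10OC(C)c9c(C(C)C)cc(C(C)C)cc9C(C)C)Oc5cccc6cccc(O4)c56)c3ccc(OC)c1c23 | intermediate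
28 | bis-enone: 9-O-methyl ether of the auxiliary-protected target | O=C1C=Cc2cc8c(C4([C@@H]%10C(=O)C=C[C@]8%10OC(C)c9c(C(C)C)cc(C(C)C)cc9C(C)C)Oc5cccc6cccc(O4)c56)c3ccc(OC)c1c23 | intermediate
29 | 1-(2,4,6-triisopropylphenyl)ethyl ether of spiropreussione B at the tertiary alcohol | O=C1C=Cc2cc8c(C4([C@@H]%10C(=O)C=C[C@]8%10OC(C)c9c(C(C)C)cc(C(C)C)cc9C(C)C)Oc5cccc6cccc(O4)c56)c3ccc(O)c1c23 | intermediate
30 | spiropreussione B, (S) at the ring-fusion CH, (R) at the carbinol carbon | O=C1C=Cc2cc8c(C4([C@@H]%10C(=O)C=C[C@]8%10O)Oc5cccc6cccc(O4)c56)c3ccc(O)c1c23 | target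

**Step count and risks**

Total: 20 steps. Longest linear sequence: 20 steps (1 to 30); compounds 3, 11, 13, 19 and 21 are bought.

Step 13. After oxidative addition, the palladium alkoxide of this very hindered secondary alcohol may form slowly or undergo beta-hydride elimination, so that reduction of the triflate to the indene, or S–O cleavage back to the base-labile ketone, outruns C–O reductive elimination. Fallback: from ketone 17, condensation with hydrazine hydrate (EtOH, rt) would give the hydrazone F3, and iodine with tetramethylguanidine (Barton vinyl iodide synthesis) the alkenyl iodide F4. Copper-catalysed Ullmann-type C–O coupling of F4 with alcohol 19 (CuI, 3,4,7,8-tetramethyl-1,10-phenanthroline, Cs2CO3, toluene, 90 °C) comes back to the route at enol ether 20.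

Step 9. Hydride transfer from the crowded acetal C–H (flanked by iodine and the peri hydrogen, and less hydridic than an alkyl acetal because both oxygens are aryl-bound) may be slow, which would let the trityl cation alkylate the electron-rich dioxynaphthalene instead. Fallback: from aldehyde 10, Roskamp homologation with methyl diazoacetate (SnCl2 cat., CH2Cl2) would give the beta-keto ester F1. Its enol triflation (Tf2O, iPr2NEt, CH2Cl2, −78 °C; the 1,3-dicarbonyl is far more acidic than the ring ketone) gives the (Z)-enol triflate F2. Diol 11 with Cs2CO3 in MeCN then replaces triflate by addition–elimination and closes the ketal by intramolecular oxa-Michael addition of the second naphthol oxygen, coming back at ester 15.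

Step 14. The ketene must bond to a vinylic carbon next to a spiro quaternary centre; if addition is slow, ketene oligomerisation and ZnCl2-induced opening of the dioxolane or of the donor–acceptor cyclobutanone would take over. Fallback: from enol ether 20, the keteniminium salt made from N,N-dimethylacetamide, Tf2O and 2,4,6-collidine (ClCH2CH2Cl, 0 °C to rt), a stronger electrophile generated without zinc, would add in a stepwise cationic [2+2] with the same regiochemistry to give the cyclobutaniminium triflate F5. Hydrolysis with aqueous NaHCO3 gives cyclobutanone 24 directly, so step 15 is skipped and the route is rejoined at 24.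

**Further compounds**

F1 | step 9 | methyl 3-(5-iodo-9-methoxy-1-oxo-2,3-dihydro-1H-phenalen-6-yl)-3-oxopropanoate | O=C1CCc2cc(I)c(C(=O)CC(=O)OC)c3ccc(OC)c1c23
F2 | step 9 | methyl (Z)-3-(5-iodo-9-methoxy-1-oxo-2,3-dihydro-1H-phenalen-6-yl)-3-(trifluoromethylsulfonyloxy)prop-2-enoate | O=C1CCc2cc(I)c(/C(OS(=O)(=O)C(F)(F)F)=C/C(=O)OC)c3ccc(OC)c1c23
F3 | step 13 | hydrazone of ketone 17 | C17(OCCO7)CCc2cc8c(C4(CC8=NN)Oc5cccc6cccc(O4)c56)c3ccc(OC)c1c23
F4 | step 13 | alkenyl iodide corresponding to enol triflate 18 | C17(OCCO7)CCc2cc8c(C4(C=C8I)Oc5cccc6cccc(O4)c56)c3ccc(OC)c1c23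
F5 | step 14 | N,N-dimethylcyclobutaniminium triflate corresponding to cyclobutanone 24 | C17(OCCO7)CCc2cc8c(C4([C@@H]%10C(=[N+](C)C)C[C@]8%10OC(C)c9c(C(C)C)cc(C(C)C)cc9C(C)C)Oc5cccc6cccc(O4)c56)c3ccc(OC)c1c23.[O-]S(=O)(=O)C(F)(F)F
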